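**Plan**

- The retrosynthesis cuts ring C (the cycloheptene) twice in one stroke: the C(CH3)=CH double bond, and the bond from the C(CH3)2 carbon to the neighbouring C/D ring-fusion CH.
- What makes this possible: that ring-fusion CH is β to the carbinol carbon of ring D (a masked ketone), so it is the β-carbon of a cyclopentenone and accepts a tertiary radical centred on C(CH3)2; the only C=C of the target lies between the two pieces as a ring-closing-metathesis retron.
- The pieces are the redox-active ester 23 (rings A and B, the two-carbon link, the future quaternary carbon) and the enone 27 (future ring D).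
- Forward order: ring B is the starting dione; ring A (oxepane) is closed by epoxide opening; the chain is grown by cross-metathesis and an Ireland–Claisen rearrangement; rings C and D are joined in step 16; the ring-D carbinol and the ring-A ketone come last.
- Stereochemistry: CBS desymmetrisation (A/B fusion); hydride shift and equatorial methyl addition under substrate control (ring B); CBS reduction plus Claisen chirality transfer (chain-bearing CH of ring C); the removable silyloxy group of 27 (C/D fusion); convex-face hydration (ring-D carbinol).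

Key step: step 16

Assumption: the target is made exactly as its SMILES specifies (cis-fused oxepane/cyclohexane, cis-fused hydroazulene); the oxepane carbinol carbon is carried as an epimer mixture until its final oxidation, and both oxazaborolidine reductions are taken to follow the usual large/small-substituent model (otherwise the enantiomeric catalyst is used).

Step 1
Reactants: 1 2-methylcyclohexane-1,3-dione; 2 acrolein
Product: 3 3-(1-methyl-2,6-dioxocyclohexyl)propanal
Conditions: H2O, rt
Reagents that add atoms: none
Why: Michael addition of the enolised 1,3-dione to acrolein in water is a standard way to build the quaternary carbon of 2,2-disubstituted cyclohexane-1,3-diones.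

Step 2
Reactants: 3 3-(1-methyl-2,6-dioxocyclohexyl)propanal; 4 isopropyltriphenylphosphonium iodide
Product: 5 2-methyl-2-(4-methylpent-3-en-1-yl)cyclohexane-1,3-dione
Conditions: 4, n-BuLi, THF, 0 °C; then 3, −78 °C to rt
Reagents that add atoms: none
Why: Wittig olefination with the non-stabilised isopropylidene ylide should be chemoselective for the aldehyde, because both ketones are flanked by the quaternary carbon and react far more slowly.

Step 3
Reactants: 5 2-methyl-2-(4-methylpent-3-en-1-yl)cyclohexane-1,3-dione
Product: 6 (2R,3R)-3-hydroxy-2-methyl-2-(4-methylpent-3-en-1-yl)cyclohexan-1-one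
Conditions: (S)-2-methyl-CBS-oxazaborolidine (20 mol %), catecholborane (1.2 equiv), PhNEt2, PhMe, −60 °C
Reagents that add atoms: none
Why: Corey–Bakshi–Shibata reduction desymmetrises the prochiral diketone: the catalyst fixes the carbinol configuration and hydride enters the carbonyl it can reach anti to the larger homoprenyl arm, so both stereocentres (hydroxyl cis to homoprenyl) should be set in one step.

Step 4
Reactants: 6 (2R,3R)-3-hydroxy-2-methyl-2-(4-methylpent-3-en-1-yl)cyclohexan-1-one
Product: 8 (5aR,9aR)-3-hydroxy-2,2,5a-trimethyloctahydro-1-benzoxepin-6(2H)-one (C-3 epimers), via epoxy ketol 7 (not isolated)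
Conditions: mCPBA (1.1 equiv), CH2Cl2, 0 °C; then CSA (10 mol %), 0 °C to rt
Reagents that add atoms: 3-chloroperoxybenzoic acid, O=C(OO)c1cccc(Cl)c1
Why: Prilezhaev epoxidation of the trisubstituted alkene followed by acid-catalysed 7-endo epoxide opening, the ring hydroxyl attacking the tertiary (Markovnikov) carbon, should close the cis-fused oxepane ring A without touching the two stereocentres; the new carbinol epimers are erased by the final oxidation.

Step 5
Reactants: 8 (5aR,9aR)-3-hydroxy-2,2,5a-trimethyloctahydro-1-benzoxepin-6(2H)-one
Product: 9 ring-AB enol triflate (6-trifluoromethanesulfonyloxy-6,7-ene)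
Conditions: KN(SiMe3)2 (2.2 equiv), THF, −78 °C; PhNTf2 (1.1 equiv), −78 to 0 °C; aq. NH4Cl
Reagents that add atoms: N-phenylbis(trifluoromethanesulfonimide), O=S(=O)(N(c1ccccc1)S(=O)(=O)C(F)(F)F)C(F)(F)F
Why: The ketone has a single enolisable α-position, so enolate formation and O-sulfonylation should give one enol triflate, the second equivalent of base only converting the hydroxyl into its alkoxide.

Step 6
Reactants: 9 ring-AB enol triflate; 10 but-3-en-1-ylmagnesium bromide
Product: 11 ring-AB diene (6-butenyl-6,7-ene, 3-ol)
Conditions: Fe(acac)3 (5 mol %), 10 (2.3 equiv), THF/NMP, −30 °C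
Reagents that add atoms: none
Why: Iron-catalysed Kumada-type cross-coupling of alkenyl triflates with alkyl Grignard reagents is fast at low temperature and free of β-hydride elimination, so the butenyl chain should be attached cleanly to the ring sp2 carbon.

Step 7
Reactants: 11 ring-AB diene
Product: 13 ring-AB 7-ketone (butenyl chain cis to the angular methyl group), via epoxide 12 (not isolated)
Conditions: dimethyldioxirane (1.1 equiv), acetone/CH2Cl2, −20 °C; evaporate; LiClO4 (5 M in Et2O), rt
Reagents that add atoms: dimethyldioxirane, CC1(C)OO1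
Why: Epoxidation of the electron-rich trisubstituted ring alkene (the terminal alkene reacts far more slowly) on the convex face of the cis-fused bicycle, then a Meinwald rearrangement in which hydride migrates to the tertiary cation anti to the departing oxygen, should transpose the oxygen into a ketone and set the α-CH with the chain cis to the angular methyl group.

Step 8
Reactants: 13 ring-AB 7-ketone
Product: 14 ring-AB diol (tertiary 7-hydroxyl cis to the butenyl chain and to the angular methyl group)
Conditions: CeCl3 (anhydrous, 3 equiv), MeMgBr (3.5 equiv), THF, −78 °C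
Reagents that add atoms: methylmagnesium bromide, C[Mg]Br
Why: The weakly basic organocerium reagent adds without enolising the α-stereocentre and from the equatorial direction, axial attack being blocked by the syn-axial angular methyl group, which should give the axial tertiary alcohol cis to the side chain.

Step 9
Reactants: 14 ring-AB diol; 15 3-methylbut-3-en-2-one
Product: 16 (E)-3-methylhex-3-en-2-one carrying the ring-AB diol at C-6
Conditions: 15 (5 equiv), second-generation Hoveyda–Grubbs catalyst (5 mol %), CH2Cl2, 40 °C
Reagents that add atoms: none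
Why: Olefin cross-metathesis of a terminal alkene with a 1,1-disubstituted enone that does not homodimerise should give the trisubstituted enone with the thermodynamically favoured E geometry.

Step 10
Reactants: 16 (E)-enone
Product: 17 (2S,3E)-allylic alcohol
Conditions: (R)-2-methyl-CBS-oxazaborolidine (20 mol %), catecholborane (3.5 equiv), PhMe, −78 °C
Reagents that add atoms: none
Why: Corey–Bakshi–Shibata reduction of the α-methyl enone, the alkenyl group acting as the large substituent, should give the (S)-carbinol under catalyst control, the remote ring stereocentres having no influence.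

Step 11
Reactants: 17 (2S,3E)-allylic alcohol; 18 isobutyric anhydride
Product: 19 bis-isobutyrate (allylic and ring-A secondary hydroxyl groups esterified)
Conditions: 18 (3 equiv), Et3N, DMAP (20 mol %), CH2Cl2, rt
Reagents that add atoms: none
Why: DMAP-catalysed acylation esterifies both secondary hydroxyl groups and leaves the tertiary one free, which installs the isobutyrate for the rearrangement and protects the ring-A carbinol.

Step 12
Reactants: 19 bis-isobutyrate
Product: 21 (3R,4E)-2,2,4-trimethyl-3-[2-(ring-AB)ethyl]hex-4-enoic acid, via silyl ketene acetal 20 (not isolated)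
Conditions: LiN(iPr)2 (4 equiv), Me3SiCl (6 equiv), THF, −78 °C to 60 °C; then 1 M HCl
Reagents that add atoms: none
Why: Ireland–Claisen rearrangement of the isobutyrate silyl ketene acetal (no enolate-geometry issue) through a chair transition state with the carbinol methyl group equatorial should join the new gem-dimethyl quaternary carbon to the allylic terminus with 1,3-transfer of chirality, setting the chain-bearing stereocentre and an (E)-propenyl group.

Step 13
Reactants: 21 hexenoic acid; 22 N-hydroxyphthalimide
Product: 23 N-acyloxyphthalimide (redox-active ester) of 21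
Conditions: 22 (1.2 equiv), N,N'-diisopropylcarbodiimide, DMAP (10 mol %), CH2Cl2, rt
Reagents that add atoms: none
Why: Carbodiimide coupling converts the hindered acid into the redox-active ester from which the tertiary radical is released by single-electron reduction.

Step 14
Reactants: 24 (R)-4-(tert-butyldimethylsilyloxy)cyclopent-2-en-1-one
Product: 25 (R)-4-(tert-butyldimethylsilyloxy)-2-iodocyclopent-2-en-1-one
Conditions: I2, pyridine, CH2Cl2, 0 °C to rt
Reagents that add atoms: iodine, II
Why: α-Iodination of the enone by the iodine–pyridine addition/elimination sequence is standard for cyclopentenones and leaves the silyloxy stereocentre untouched.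

Step 15
Reactants: 25 (R)-2-iodo enone; 26 allyltributylstannane
Product: 27 (R)-2-allyl-4-(tert-butyldimethylsilyloxy)cyclopent-2-en-1-one
Conditions: Pd2(dba)3 (2.5 mol %), AsPh3 (10 mol %), NMP, rt
Reagents that add atoms: none
Why: Stille coupling of the α-iodoenone under neutral conditions should introduce the allyl arm without β-elimination of the silyloxy group.

Step 16
Reactants: 23 N-acyloxyphthalimide; 27 (R)-2-allyl-4-silyloxycyclopentenone
Product: 29 cis-fused hydroazulenone silyl ether (rings C and D joined to the A/B half), via Giese adduct 28 (not isolated)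
Conditions: [Ru(bpy)3](PF6)2 (1 mol %), Hantzsch ester (1.5 equiv), 27 (1.5 equiv), CH2Cl2, blue LEDs, rt; then, light off, second-generation Hoveyda–Grubbs catalyst (10 mol %), 40 °C
Reagents that add atoms: none
Why: The photoreduced ruthenium complex transfers an electron to 23, which loses phthalimide anion and CO2 to give the tertiary radical at the gem-dimethyl carbon; this nucleophilic radical adds to the β-carbon of enone 27, the α-keto radical is reduced to the ketone by the Hantzsch ester, and the ruthenium alkylidene added to the same flask then joins the allyl and propenyl groups with loss of propene. The closest known reaction types are the reductive photoredox coupling of tertiary redox-active esters with cyclopentenones (Giese addition) and ring-closing metathesis to trisubstituted cycloheptenes, here run as one operation. The radical addition is the intermolecular bond that unites the two halves, and the seven-membered ring C is closed by the metathesis, which also completes the cis-fused hydroazulene. The ring-fusion CH next to the quaternary carbon is set by attack of the radical anti to the silyloxy group on the neighbouring ring carbon, and the α-CH by hydrogen delivery anti to the very bulky new substituent, which leaves the allyl arm cis to it. The step needs the radical to choose the enone over the two unactivated alkenes and the cis α-centre to survive until the ring is closed; the first is secured by the polarity match of the nucleophilic radical with the electron-poor enone, the second by the neutral, base-free conditions of both stages.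

Step 17
Reactants: 29 cis-fused hydroazulenone silyl ether
Product: 30 cis-fused hydroazulene cyclopentenone
Conditions: DBU (1.2 equiv), CH2Cl2, 0 °C
Reagents that add atoms: none
Why: E1cB elimination of the β-silyloxy group through the less hindered ketone enolate removes the stereodirecting oxygen once it has done its work and is expected to be much faster than epimerisation at the ring-fusion α-carbon.

Step 18
Reactants: 30 cis-fused hydroazulene cyclopentenone
Product: 31 cis-fused hydroazulenone
Conditions: H2 (1 atm), RhCl(PPh3)3 (5 mol %), benzene, rt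
Reagents that add atoms: none
Why: Homogeneous hydrogenation with RhCl(PPh3)3 should reduce the unhindered disubstituted enone C=C and leave the hindered trisubstituted ring-C alkene, the ester and all stereocentres untouched.

Step 19
Reactants: 31 cis-fused hydroazulenone
Product: 32 exocyclic methylene compound
Conditions: Zn, CH2Br2, TiCl4, THF/CH2Cl2, 0 °C to rt
Reagents that add atoms: dibromomethane, BrCBr
Why: Takai–Lombardo methylenation is non-basic and should convert the hindered, epimerisable cyclopentanone into the exocyclic alkene without loss of the cis ring fusion.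

Step 20
Reactants: 32 exocyclic methylene compound
Product: 34 ring-D tertiary alcohol (ring-A isobutyrate), via hydroperoxide 33 (not isolated)
Conditions: Mn(dpm)3 (10 mol %), PhSiH3 (2 equiv), O2 (1 atm), iPrOH/CH2Cl2, 0 °C; then PPh3
Reagents that add atoms: dioxygen, O=O
Why: In this Mukaiyama hydration a hydrogen atom is transferred to the less hindered 1,1-disubstituted alkene (the trisubstituted ring-C alkene reacts more slowly) and the tertiary radical is trapped by O2 on the convex face of the cis-fused hydroazulene, anti to ring C, so that the hydroxyl should end cis to the ring-fusion hydrogen.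

Step 21
Reactants: 34 ring-D tertiary alcohol (ring-A isobutyrate)
Product: 35 triol
Conditions: LiAlH4, THF, 0 °C to rt; aqueous work-up
Reagents that add atoms: none
Why: LiAlH4 cleaves the hindered isobutyrate reductively, no other reducible group being present.

Step 22
Reactants: 35 triol
Product: 36 CNP0194989.5
Conditions: Dess–Martin periodinane, NaHCO3, CH2Cl2, rt
Reagents that add atoms: none
Why: Dess–Martin oxidation affects only the single secondary alcohol, the two tertiary alcohols being inert, and so gives the ring-A ketone of the target.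

**Compound list**

1 | 2-methylcyclohexane-1,3-dione | CC1C(=O)CCCC1=O | starting material
2 | acrolein | C=CC=O | starting material
3 | 3-(1-methyl-2,6-dioxocyclohexyl)propanal | O=CCCC1(C)C(=O)CCCC1=O | intermediate
4 | isopropyltriphenylphosphonium iodide | CC(C)[P+](c1ccccc1)(c1ccccc1)c1ccccc1.[I-] | starting material
5 | 2-methyl-2-(4-methylpent-3-en-1-yl)cyclohexane-1,3-dione | CC(C)=CCCC1(C)C(=O)CCCC1=O | intermediate
6 | (2R,3R)-3-hydroxy-2-methyl-2-(4-methylpent-3-en-1-yl)cyclohexan-1-one (hydroxyl cis to the homoprenyl arm) | O=C1[C@](C)(CCC=C(C)C)[C@H](O)CCC1 | intermediate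
7 | (2R,3R)-2-[2-(3,3-dimethyloxiran-2-yl)ethyl]-3-hydroxy-2-methylcyclohexan-1-one (epoxide epimers) | O=C1[C@](C)(CCC2OC2(C)C)[C@H](O)CCC1 | intermediate
8 | (5aR,9aR)-3-hydroxy-2,2,5a-trimethyloctahydro-1-benzoxepin-6(2H)-one (cis-fused rings A/B; C-3 epimers) | O=C1[C@]2(C)CCC(O)C(C)(C)O[C@@H]2CCC1 | intermediate
9 | ring-AB enol triflate: 3-hydroxy-2,2,5a-trimethyl-2,3,4,5,5a,8,9,9a-octahydro-1-benzoxepin-6-yl trifluoromethanesulfonate (ring fusion as in 8) | FC(F)(F)S(=O)(=O)OC1=CCC[C@H]2OC(C)(C)C(O)CC[C@@]12C | intermediate
10 | but-3-en-1-ylmagnesium bromide | C=CCC[Mg]Br | starting material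
11 | ring-AB diene: 6-(but-3-en-1-yl)-2,2,5a-trimethyl-2,3,4,5,5a,8,9,9a-octahydro-1-benzoxepin-3-ol (ring fusion as in 8) | C=CCCC1=CCC[C@H]2OC(C)(C)C(O)CC[C@@]12C | intermediate
12 | 6,7-epoxide of 11 (oxygen on the face of the angular methyl group) | C=CCC[C@]13[C@]2(C)CCC(O)C(C)(C)O[C@@H]2CC[C@H]1O3 | intermediate
13 | ring-AB ketone: 6-(but-3-en-1-yl)-3-hydroxy-2,2,5a-trimethyloctahydro-1-benzoxepin-7(2H)-one (butenyl cis to the angular methyl group) | C=CCC[C@H]1[C@]2(C)CCC(O)C(C)(C)O[C@@H]2CCC1=O | intermediate
14 | ring-AB diol: 6-(but-3-en-1-yl)-2,2,5a,7-tetramethyldecahydro-1-benzoxepine-3,7-diol (7-hydroxyl cis to the butenyl chain and the angular methyl group) | C=CCC[C@H]1[C@]2(C)CCC(O)C(C)(C)O[C@@H]2CC[C@@]1(C)O | intermediate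
15 | 3-methylbut-3-en-2-one | CC(=O)C(C)=C | starting material
16 | (E)-3-methyl-6-(ring-AB diol-6-yl)hex-3-en-2-one | CC(=O)/C(C)=C/CC[C@H]1[C@]2(C)CCC(O)C(C)(C)O[C@@H]2CC[C@@]1(C)O | intermediate
17 | (2S,3E)-3-methyl-6-(ring-AB diol-6-yl)hex-3-en-2-ol | C[C@H](O)/C(C)=C/CC[C@H]1[C@]2(C)CCC(O)C(C)(C)O[C@@H]2CC[C@@]1(C)O | intermediate
18 | isobutyric anhydride | CC(C)C(=O)OC(=O)C(C)C | starting material
19 | bis-isobutyrate of 17 (allylic and ring-A secondary hydroxyl groups) | CC(C)C(=O)O[C@@H](C)/C(C)=C/CC[C@H]1[C@]2(C)CCC(OC(=O)C(C)C)C(C)(C)O[C@@H]2CC[C@@]1(C)O | intermediate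
20 | bis(trimethylsilyl ketene acetal) of 19 with the tertiary hydroxyl as trimethylsilyl ether | CC(C)=C(O[Si](C)(C)C)O[C@@H](C)/C(C)=C/CC[C@H]1[C@]2(C)CCC(OC(O[Si](C)(C)C)=C(C)C)C(C)(C)O[C@@H]2CC[C@@]1(C)O[Si](C)(C)C | intermediate
21 | (3R,4E)-2,2,4-trimethyl-3-[2-(ring-AB)ethyl]hex-4-enoic acid (ring-A hydroxyl as isobutyrate) | OC(=O)C(C)(C)[C@@H](/C(C)=C/C)CC[C@H]1[C@]2(C)CCC(OC(=O)C(C)C)C(C)(C)O[C@@H]2CC[C@@]1(C)O | intermediate
22 | N-hydroxyphthalimide | ON1C(=O)c2ccccc2C1=O | starting material
23 | 1,3-dioxoisoindolin-2-yl ester (N-acyloxyphthalimide) of acid 21 | O=C(ON1C(=O)c2ccccc2C1=O)C(C)(C)[C@@H](/C(C)=C/C)CC[C@H]1[C@]2(C)CCC(OC(=O)C(C)C)C(C)(C)O[C@@H]2CC[C@@]1(C)O | intermediate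
24 | (R)-4-(tert-butyldimethylsilyloxy)cyclopent-2-en-1-one | O=C1C=C[C@H](O[Si](C)(C)C(C)(C)C)C1 | starting material
25 | (R)-4-(tert-butyldimethylsilyloxy)-2-iodocyclopent-2-en-1-one | O=C1C(I)=C[C@H](O[Si](C)(C)C(C)(C)C)C1 | intermediate
26 | allyltributylstannane | C=CC[Sn](CCCC)(CCCC)CCCC | starting material
27 | (R)-2-allyl-4-(tert-butyldimethylsilyloxy)cyclopent-2-en-1-one | C=CCC1=C[C@H](O[Si](C)(C)C(C)(C)C)CC1=O | intermediate
28 | Giese adduct: 2-allyl-3-(tert-alkyl)-4-silyloxycyclopentanone, allyl cis and silyloxy trans to the tert-alkyl group | C=CC[C@H]1[C@H]([C@H](O[Si](C)(C)C(C)(C)C)CC1=O)C(C)(C)[C@@H](/C(C)=C/C)CC[C@H]1[C@]2(C)CCC(OC(=O)C(C)C)C(C)(C)O[C@@H]2CC[C@@]1(C)O | intermediate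
29 | cis-fused hydroazulenone silyl ether (ring-fusion hydrogens and the hydrogen at the chain-bearing carbon syn; silyloxy on the same face) | CC1=CC[C@H]2[C@H]([C@H](O[Si](C)(C)C(C)(C)C)CC2=O)C(C)(C)[C@@H]1CC[C@H]1[C@]2(C)CCC(OC(=O)C(C)C)C(C)(C)O[C@@H]2CC[C@@]1(C)O | intermediate
30 | cis-fused hydroazulene cyclopentenone | CC1=CC[C@H]2[C@H](C=CC2=O)C(C)(C)[C@@H]1CC[C@H]1[C@]2(C)CCC(OC(=O)C(C)C)C(C)(C)O[C@@H]2CC[C@@]1(C)O | intermediate
31 | cis-fused hydroazulenone | CC1=CC[C@H]2[C@H](CCC2=O)C(C)(C)[C@@H]1CC[C@H]1[C@]2(C)CCC(OC(=O)C(C)C)C(C)(C)O[C@@H]2CC[C@@]1(C)O | intermediate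
32 | exocyclic methylene compound (ring-D ketone replaced by C=CH2) | CC1=CC[C@H]2[C@H](CCC2=C)C(C)(C)[C@@H]1CC[C@H]1[C@]2(C)CCC(OC(=O)C(C)C)C(C)(C)O[C@@H]2CC[C@@]1(C)O | intermediate
33 | ring-D tertiary hydroperoxide (OOH cis to the ring-fusion hydrogen) | CC1=CC[C@H]2[C@H](CC[C@]2(C)OO)C(C)(C)[C@@H]1CC[C@H]1[C@]2(C)CCC(OC(=O)C(C)C)C(C)(C)O[C@@H]2CC[C@@]1(C)O | intermediate
34 | ring-D tertiary alcohol, ring-A isobutyrate | CC1=CC[C@H]2[C@H](CC[C@]2(C)O)C(C)(C)[C@@H]1CC[C@H]1[C@]2(C)CCC(OC(=O)C(C)C)C(C)(C)O[C@@H]2CC[C@@]1(C)O | intermediate
35 | triol (ring-A secondary alcohol, epimers) | CC1=CC[C@H]2[C@H](CC[C@]2(C)O)C(C)(C)[C@@H]1CC[C@H]1[C@]2(C)CCC(O)C(C)(C)O[C@@H]2CC[C@@]1(C)O | intermediate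
36 | CNP0194989.5 | CC1=CC[C@H]2[C@H](CC[C@]2(C)O)C(C)(C)[C@@H]1CC[C@H]1[C@]2(C)CCC(=O)C(C)(C)O[C@@H]2CC[C@@]1(C)O | target

**Step count and risks**

Total step count: 22. Longest linear sequence: 20 (steps 1–13 and 16–22).

Steps most likely to fail:

1. Step 16. The hindered tertiary radical may be reduced to the alkane before it adds to the α,γ-disubstituted enone. By-products of the photochemical stage may also deactivate the ruthenium alkylidene, so that ring closure stalls and the cis α-centre slowly epimerises. The fallback sets out from acid 21 and comes back at 29. Acid 21 is converted with 2-mercaptopyridine N-oxide and DCC into the O-acyl thiohydroxamate, the Barton ester F1. Visible-light chain decomposition of F1 in the presence of an excess of 27 adds the radical and transfers the pyridylthio group, which should give the α-(pyridin-2-ylsulfanyl) ketone F2. Bu3SnH/AIBN then replaces sulfur by hydrogen from the face away from the quaternary arm to give 28, which is purified and cyclised to 29 by ring-closing metathesis in a separate operation.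

2. Step 7. The dioxirane may attack the face of the ring alkene that carries ring A, or in the Lewis-acid stage the ring CH2 may migrate instead of hydride, contracting ring B. The fallback sets out from 11 and comes back at 13. Epoxide 12 is isolated and opened reductively with Cp2TiCl2, Zn and cyclohexa-1,4-diene (C–O homolysis at the tertiary carbon, then hydrogen-atom transfer) to the ring-B secondary alcohol F3. Selective oxidation of this less hindered carbinol with Ag2CO3 on Celite, in the presence of the neopentyl ring-A hydroxyl, should give 13; the α-centre can then be equilibrated with DBU if needed.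

3. Step 4. The epoxide may open in the 6-exo sense at its secondary carbon, giving a tetrahydropyran instead of the oxepane. The fallback sets out from 6 and comes back at 8. Alkene 6 is cyclised with Hg(OCOCF3)2 in MeNO2, where Markovnikov attack of the hydroxyl on the tertiary carbon of the mercurinium ion is strongly preferred; after NaCl exchange this should give the alkylmercuric chloride F4. Oxidative demercuration (NaBH4, O2, DMF) then installs the hydroxyl and gives 8.

**Further compounds**

F1 | step 16 | Barton ester of acid 21 (2-thioxopyridin-1(2H)-yl ester) | S=C1C=CC=CN1OC(=O)C(C)(C)[C@@H](/C(C)=C/C)CC[C@H]1[C@]2(C)CCC(OC(=O)C(C)C)C(C)(C)O[C@@H]2CC[C@@]1(C)O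
F2 | step 16 | 2-allyl-2-(pyridin-2-ylsulfanyl)-3-(tert-alkyl)-4-silyloxycyclopentanone adduct (either epimer at the sulfur-bearing carbon) | C=CCC1(Sc2ccccn2)[C@H]([C@H](O[Si](C)(C)C(C)(C)C)CC1=O)C(C)(C)[C@@H](/C(C)=C/C)CC[C@H]1[C@]2(C)CCC(OC(=O)C(C)C)C(C)(C)O[C@@H]2CC[C@@]1(C)O
F3 | step 7 | ring-B secondary alcohol: 6-(but-3-en-1-yl)-2,2,5a-trimethyldecahydro-1-benzoxepine-3,7-diol | C=CCC[C@H]1[C@]2(C)CCC(O)C(C)(C)O[C@@H]2CC[C@H]1O
F4 | step 4 | alkylmercuric chloride: 3-(chloromercurio)-2,2,5a-trimethyloctahydro-1-benzoxepin-6(2H)-one | O=C1[C@]2(C)CCC([Hg]Cl)C(C)(C)O[C@@H]2CCC1
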